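**Strategy.** The tetrahydrochromone half is read as the cyclised enol of a 2-acylcyclohexenone: O1–C8a=C4a–C4=O is a β-diketone enol ether. Everything rests on excising C4a from the carbocycle (C4a, C5–C8, C8a), which leaves a cyclopentenone (C8a, C5–C8) already carrying the trans C7/C8 oxygens. In the key step a Lewis acid makes an alkynyl diazomethyl ketone insert its diazo carbon between the carbonyl carbon and the vinylic carbon of that enone (one-carbon ring expansion, vinyl shift), and the new enol closes onto the ynone, so carbocycle and pyranone arise in one operation. The C5=C6 bond so delivered is epoxidised under 7-OH direction and opened at C5 by the second chromone's 6-phenol.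

Key step: step 4

Remark: chromone numbering (O1, C2–C4, C4a, C5–C8, C8a) is used for all bicyclic compounds; compounds 1, 3 and 12 are taken as commercial.

**Step 1**
Reactants: 1 (S)-4-[(tert-butyldimethylsilyl)oxy]cyclopent-2-en-1-one
Product: 2 (4R,5S)-5-acetoxy-4-[(tert-butyldimethylsilyl)oxy]cyclopent-2-en-1-one
Conditions: Mn(OAc)3·2H2O, benzene, reflux (Dean–Stark)
Reagents that add atoms: manganese(III) acetate, CC(=O)[O-].CC(=O)[O-].CC(=O)[O-].[Mn+3]
Why: Mn(III)-mediated α′-acetoxylation of an enone goes through the Mn enolate in a non-basic medium, which should spare the β-silyloxy group, and acetate is delivered to C5 anti to the neighbouring OTBS group, setting C5 trans to C4 (also the thermodynamic arrangement).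

**Step 2**
Reactants: 3 4-phenylbut-1-yne
Product: 4 5-phenylpent-2-ynoic acid
Conditions: n-BuLi, THF, −78 °C; CO2; aq. HCl
Reagents that add atoms: carbon dioxide, O=C=O
Why: Carboxylation of a lithium acetylide.

**Step 3**
Reactants: 4 5-phenylpent-2-ynoic acid
Product: 6 1-diazo-6-phenylhex-3-yn-2-one, via mixed carbonic anhydride 5 (not isolated)
Conditions: i-BuOCOCl, N-methylmorpholine, THF, −20 °C; CH2N2 (1.2 equiv), Et2O, −30 to 0 °C
Reagents that add atoms: diazomethane, C=[N+]=[N-]
Why: Acylation of diazomethane by a mixed anhydride (first stage of the Arndt–Eistert sequence); near-stoichiometric diazomethane at low temperature should keep dipolar cycloaddition to the ynone in check.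

**Step 4**
Reactants: 2 (4R,5S)-5-acetoxy-4-[(tert-butyldimethylsilyl)oxy]cyclopent-2-en-1-one; 6 1-diazo-6-phenylhex-3-yn-2-one
Product: 8 (7R,8S)-7-[(tert-butyldimethylsilyl)oxy]-4-oxo-2-(2-phenylethyl)-7,8-dihydro-4H-chromen-8-yl acetate, via ring-expanded ynone enol 7 (not isolated)
Conditions: BF3·OEt2 (0.2 equiv), CH2Cl2, slow addition of 6, −78 to −30 °C; then DMAP (0.5 equiv), 0 °C to rt
Reagents that add atoms: none
Why: BF3 activates the C1 carbonyl of 2, the nucleophilic diazo carbon of 6 adds 1,2 to give a β-oxido diazonium, and the vinylic C2–C1 bond shifts to the diazonium carbon as N2 leaves, so the diazo carbon becomes C4a between C8a (old C1) and C5 (old C2) and the cyclopentenone becomes the six-membered ring of enol 7. The closest known reaction type is the Lewis acid-promoted Tiffeneau–Demjanov-type (Büchner–Curtius–Schlotterbeck) homologation of cyclic ketones and enones with acceptor-substituted diazomethanes, followed by amine-catalysed cycloisomerisation of an enolised 2-alkynoyl ketone to a 4-pyranone. The carbocycle is not closed but expanded by the 1,2-shift, while the pyranone closes by 6-endo-dig oxa-Michael addition of the C8a enol oxygen to the β-carbon of the ynone. No stereocentre is formed: C7 and C8 are carried over from 2 untouched, and trans is also the thermodynamic arrangement at the enolisable C8. The step needs migration of the sp2 carbon and not of the acetoxy-bearing C5 of 2, which the higher migratory aptitude of vinyl and the inductive deactivation by the α-acetoxy group should secure, and it needs 1,2-addition in place of dipolar cycloaddition at C=C, which Lewis-acid activation at low temperature favours. Vinylogous loss of the C7 silyloxy group from 7 (aromatisation) should be held back by the poor leaving group and by fast ring closure.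

**Step 5**
Reactants: 8 (7R,8S)-7-[(tert-butyldimethylsilyl)oxy]-4-oxo-2-(2-phenylethyl)-7,8-dihydro-4H-chromen-8-yl acetate
Product: 10 (7R,8S)-7,8-dihydroxy-2-(2-phenylethyl)-7,8-dihydro-4H-chromen-4-one, via desilylated monoacetate 9 (not isolated)
Conditions: TBAF, AcOH, THF, 0 °C; then K2CO3 (cat.), MeOH, 0 °C
Reagents that add atoms: none
Why: Buffered fluoride desilylation and Zemplén-type methanolysis avoid acid throughout, because this trans-dihydrodiol of a chromone should tolerate mild base but would dehydrate to a phenol under acid.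

**Step 6**
Reactants: 10 (7R,8S)-7,8-dihydroxy-2-(2-phenylethyl)-7,8-dihydro-4H-chromen-4-one
Product: 11 (5R,6S,7S,8S)-5,6-epoxy-7,8-dihydroxy-2-(2-phenylethyl)-5,6,7,8-tetrahydro-4H-chromen-4-one
Conditions: mCPBA, THF, 0 °C to rt; cold NaHCO3 wash; crude product used at once
Reagents that add atoms: mCPBA, OOC(=O)c1cccc(Cl)c1
Why: Hydroxyl-directed (Henbest) epoxidation: the pseudo-equatorial allylic 7-OH should deliver the peracid to its own face of the electron-rich C5=C6 bond, setting C6 (and provisionally C5) with the epoxide cis to 7-OH and trans to 8-OH, while the pyranone C2=C3 and the push–pull C4a=C8a bonds are inert.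

**Step 7**
Reactants: 12 1-(2,4,5-trihydroxyphenyl)ethan-1-one
Product: 13 1-[2,5-dihydroxy-4-(prop-2-en-1-yloxy)phenyl]ethan-1-one
Conditions: allyl bromide (1.0 equiv), NaHCO3, DMF, 40 °C, argon
Reagents that add atoms: allyl bromide, C=CCBr
Why: Williamson etherification at the most acidic phenol (para to the acetyl group); the 2-OH is chelated to the carbonyl and the 5-OH is not ionised by bicarbonate.

**Step 8**
Reactants: 13 1-[2,5-dihydroxy-4-(prop-2-en-1-yloxy)phenyl]ethan-1-one
Product: 15 6-hydroxy-2-(2-phenylethyl)-7-(prop-2-en-1-yloxy)-4H-chromen-4-one, via aryl diketone 14 (not isolated)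
Conditions: LiHMDS (4.2 equiv), THF, −78 °C; 3-phenylpropanoyl chloride, −78 °C to rt; aq. HCl; then AcOH, cat. H2SO4, 90 °C
Reagents that add atoms: 3-phenylpropanoyl chloride, O=C(Cl)CCc1ccccc1
Why: Claisen-type C-acylation of the polylithiated hydroxyacetophenone followed by acid-catalysed cyclodehydration through the ortho hydroxyl (chromone closure); the allyl ether and the other phenol, which becomes the free 6-OH, do not take part.

**Step 9**
Reactants: 11 (5R,6S,7S,8S)-5,6-epoxy-7,8-dihydroxy-2-(2-phenylethyl)-5,6,7,8-tetrahydro-4H-chromen-4-one; 15 6-hydroxy-2-(2-phenylethyl)-7-(prop-2-en-1-yloxy)-4H-chromen-4-one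
Product: 16 6-{[(5S,6S,7R,8S)-6,7,8-trihydroxy-4-oxo-2-(2-phenylethyl)-5,6,7,8-tetrahydro-4H-chromen-5-yl]oxy}-2-(2-phenylethyl)-7-(prop-2-en-1-yloxy)-4H-chromen-4-one
Conditions: Cs2CO3 (0.3 equiv), DMF, rt to 40 °C
Reagents that add atoms: none
Why: SN2 epoxide opening by the only free phenoxide of 15 at C5, the terminus activated by the O1–C8a=C4a enol ether, with inversion, which sets C5 with the aryloxy group trans to 6-OH; the 7-OH is cis to the epoxide and cannot undergo Payne rearrangement.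

**Step 10**
Reactants: 16 6-{[(5S,6S,7R,8S)-6,7,8-trihydroxy-4-oxo-2-(2-phenylethyl)-5,6,7,8-tetrahydro-4H-chromen-5-yl]oxy}-2-(2-phenylethyl)-7-(prop-2-en-1-yloxy)-4H-chromen-4-one
Product: 17 7-hydroxy-6-{[(5S,6S,7R,8S)-6,7,8-trihydroxy-4-oxo-2-(2-phenylethyl)-5,6,7,8-tetrahydro-4H-chromen-5-yl]oxy}-2-(2-phenylethyl)-4H-chromen-4-one
Conditions: Pd(PPh3)4 (5 mol %), morpholine, THF, rt
Reagents that add atoms: none
Why: Tsuji–Trost deallylation of the aryl allyl ether under neutral, non-reducing conditions; the C5 aryl ether sits on a tetrasubstituted push–pull alkene that should not engage Pd(0), and both pyranones survive.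

**Compound list**
1 | (S)-4-[(tert-butyldimethylsilyl)oxy]cyclopent-2-en-1-one | O=C1C=C[C@@H](O[Si](C)(C)C(C)(C)C)C1 | starting material
2 | (4R,5S)-5-acetoxy-4-[(tert-butyldimethylsilyl)oxy]cyclopent-2-en-1-one (trans) | O=C1C=C[C@@H](O[Si](C)(C)C(C)(C)C)[C@@H]1OC(C)=O | intermediate
3 | 4-phenylbut-1-yne | C#CCCc1ccccc1 | starting material
4 | 5-phenylpent-2-ynoic acid | OC(=O)C#CCCc1ccccc1 | intermediate
5 | isobutyl carbonic 5-phenylpent-2-ynoic anhydride (not isolated) | CC(C)COC(=O)OC(=O)C#CCCc1ccccc1 | intermediate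
6 | 1-diazo-6-phenylhex-3-yn-2-one | [N-]=[N+]=CC(=O)C#CCCc1ccccc1 | intermediate
7 | (1S,6R)-6-[(tert-butyldimethylsilyl)oxy]-2-hydroxy-3-(5-phenylpent-2-ynoyl)cyclohexa-2,4-dien-1-yl acetate (enol form, not isolated) | OC1=C(C(=O)C#CCCc2ccccc2)C=C[C@@H](O[Si](C)(C)C(C)(C)C)[C@@H]1OC(C)=O | intermediate
8 | (7R,8S)-7-[(tert-butyldimethylsilyl)oxy]-4-oxo-2-(2-phenylethyl)-7,8-dihydro-4H-chromen-8-yl acetate | O=c1cc(CCc2ccccc2)oc2c1C=C[C@@H](O[Si](C)(C)C(C)(C)C)[C@@H]2OC(C)=O | intermediate
9 | (7R,8S)-7-hydroxy-4-oxo-2-(2-phenylethyl)-7,8-dihydro-4H-chromen-8-yl acetate (not isolated) | O=c1cc(CCc2ccccc2)oc2c1C=C[C@@H](O)[C@@H]2OC(C)=O | intermediate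
10 | (7R,8S)-7,8-dihydroxy-2-(2-phenylethyl)-7,8-dihydro-4H-chromen-4-one (trans-diol) | O=c1cc(CCc2ccccc2)oc2c1C=C[C@@H](O)[C@@H]2O | intermediate
11 | (5R,6S,7S,8S)-5,6-epoxy-7,8-dihydroxy-2-(2-phenylethyl)-5,6,7,8-tetrahydro-4H-chromen-4-one (epoxide cis to 7-OH, trans to 8-OH) | O=c1cc(CCc2ccccc2)oc2c1[C@H]3O[C@H]3[C@@H](O)[C@@H]2O | intermediate
12 | 1-(2,4,5-trihydroxyphenyl)ethan-1-one | CC(=O)c1cc(O)c(O)cc1O | starting material
13 | 1-[2,5-dihydroxy-4-(prop-2-en-1-yloxy)phenyl]ethan-1-one | CC(=O)c1cc(O)c(OCC=C)cc1O | intermediate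
14 | 1-[2,5-dihydroxy-4-(prop-2-en-1-yloxy)phenyl]-5-phenylpentane-1,3-dione (not isolated) | O=C(CC(=O)CCc1ccccc1)c1cc(O)c(OCC=C)cc1O | intermediate
15 | 6-hydroxy-2-(2-phenylethyl)-7-(prop-2-en-1-yloxy)-4H-chromen-4-one | O=c1cc(CCc2ccccc2)oc2cc(OCC=C)c(O)cc12 | intermediate
16 | 6-{[(5S,6S,7R,8S)-6,7,8-trihydroxy-4-oxo-2-(2-phenylethyl)-5,6,7,8-tetrahydro-4H-chromen-5-yl]oxy}-2-(2-phenylethyl)-7-(prop-2-en-1-yloxy)-4H-chromen-4-one | O=c1cc(CCc2ccccc2)oc2c1[C@H](Oc1cc3c(=O)cc(CCc4ccccc4)oc3cc1OCC=C)[C@@H](O)[C@@H](O)[C@@H]2O | intermediate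
17 | 7-hydroxy-6-{[(5S,6S,7R,8S)-6,7,8-trihydroxy-4-oxo-2-(2-phenylethyl)-5,6,7,8-tetrahydro-4H-chromen-5-yl]oxy}-2-(2-phenylethyl)-4H-chromen-4-one (5-OAr and 8-OH on one face, 6-OH and 7-OH on the other) | O=c1cc(CCc2ccccc2)oc2c1[C@H](Oc1cc3c(=O)cc(CCc4ccccc4)oc3cc1O)[C@@H](O)[C@@H](O)[C@@H]2O | target

**Totals.** Total step count: 10. Longest linear sequence: 7 steps (steps 2, 3, 4, 5, 6, 9, 10, from compound 3).

**Steps most likely to fail**

1. Step 4 (key step). The acetoxy-bearing ring carbon may shift in place of the vinylic one, the diazo ketone may add as a dipole across the enone C=C, or silanol may be lost vinylogously from the enol with aromatisation before the pyranone closes. The fallback sets out from 2 and 6 and returns at 8. Compound 6 is deprotonated (LDA, THF, −78 °C) and added 1,2 to the ketone of 2, with acetic acid quench at −78 °C to forestall acetyl migration. This gives the tertiary diazo carbinol (1S,5R)-5-[(tert-butyldimethylsilyl)oxy]-2-(1-diazo-2-oxo-6-phenylhex-3-yn-1-yl)-2-hydroxycyclopent-3-en-1-yl acetate F1 as a mixture at the carbinol carbon, which is of no consequence. Rh2(OAc)4 (cat.) in CH2Cl2 at rt then forms the rhodium carbenoid, whose 1,2-vinyl shift is favoured over alkyl shift and gives 7 under neutral conditions. DMAP closes 7 to 8.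

2. Step 1. The silyloxy group may be lost by β-elimination from the metal enolate (cyclopentadienone formation), or the trans selectivity may be incomplete. The fallback sets out from 1 and returns at 10. Desilylation (aq. HF, MeCN) gives (S)-4-hydroxycyclopent-2-en-1-one F2. Its alkoxide–enolate dianion (LDA, 2.2 equiv, THF, −78 °C) cannot eliminate, because the leaving group would be an oxide dianion. It is hydroxylated with the Davis oxaziridine anti to the alkoxide (Fráter–Seebach-type induction) to give (4R,5S)-4,5-dihydroxycyclopent-2-en-1-one F3. TBSOTf and 2,6-lutidine give (4R,5S)-4,5-bis[(tert-butyldimethylsilyl)oxy]cyclopent-2-en-1-one F4. Under the conditions of step 4 with 6, F4 passes through the enol 1-{(3S,4R)-3,4-bis[(tert-butyldimethylsilyl)oxy]-2-hydroxycyclohexa-1,5-dien-1-yl}-5-phenylpent-2-yn-1-one F5 (not isolated) to (7R,8S)-7,8-bis[(tert-butyldimethylsilyl)oxy]-2-(2-phenylethyl)-7,8-dihydro-4H-chromen-4-one F6. TBAF/AcOH then gives 10.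

3. Step 9. The bimolecular opening may be slow, so that ionisation at C5 (loss of stereocontrol, solvolysis) or base-induced decomposition of the unprotected diol epoxide takes over. The fallback sets out from 11 and returns at 16. Neutral hydrolysis (H2O/THF, pH 7 buffer) opens the epoxide at C5 to (5S,6R,7R,8S)-5,6,7,8-tetrahydroxy-2-(2-phenylethyl)-5,6,7,8-tetrahydro-4H-chromen-4-one F7. Ac2O, pyridine and DMAP give its (5S,6R,7R,8S)-5,6,7,8-tetraacetate F8. BF3·OEt2 in CH2Cl2 ionises the C5 acetate, the 6-acetoxy group closes to a cis-fused acetoxonium ion, and phenol 15 attacks C5 from the opposite face (the 1,2-trans rule of glycosylation). This gives the (5S,6R,7R,8S)-5-aryl ether 6,7,8-triacetate F9. K2CO3/MeOH removes the acetates and gives 16.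

**Further compounds**
F1 | step 4 | (1S,5R)-5-[(tert-butyldimethylsilyl)oxy]-2-(1-diazo-2-oxo-6-phenylhex-3-yn-1-yl)-2-hydroxycyclopent-3-en-1-yl acetate (both C2 epimers) | [N-]=[N+]=C(C(=O)C#CCCc1ccccc1)C1(O)C=C[C@@H](O[Si](C)(C)C(C)(C)C)[C@@H]1OC(C)=O
F2 | step 1 | (S)-4-hydroxycyclopent-2-en-1-one | O=C1C=C[C@@H](O)C1
F3 | step 1 | (4R,5S)-4,5-dihydroxycyclopent-2-en-1-one | O=C1C=C[C@@H](O)[C@@H]1O
F4 | step 1 | (4R,5S)-4,5-bis[(tert-butyldimethylsilyl)oxy]cyclopent-2-en-1-one | O=C1C=C[C@@H](O[Si](C)(C)C(C)(C)C)[C@@H]1O[Si](C)(C)C(C)(C)C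
F5 | step 1 | 1-{(3S,4R)-3,4-bis[(tert-butyldimethylsilyl)oxy]-2-hydroxycyclohexa-1,5-dien-1-yl}-5-phenylpent-2-yn-1-one | OC1=C(C(=O)C#CCCc2ccccc2)C=C[C@@H](O[Si](C)(C)C(C)(C)C)[C@@H]1O[Si](C)(C)C(C)(C)C
F6 | step 1 | (7R,8S)-7,8-bis[(tert-butyldimethylsilyl)oxy]-2-(2-phenylethyl)-7,8-dihydro-4H-chromen-4-one | O=c1cc(CCc2ccccc2)oc2c1C=C[C@@H](O[Si](C)(C)C(C)(C)C)[C@@H]2O[Si](C)(C)C(C)(C)C
F7 | step 9 | (5S,6R,7R,8S)-5,6,7,8-tetrahydroxy-2-(2-phenylethyl)-5,6,7,8-tetrahydro-4H-chromen-4-one | O=c1cc(CCc2ccccc2)oc2c1[C@H](O)[C@@H](O)[C@@H](O)[C@@H]2O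
F8 | step 9 | (5S,6R,7R,8S)-4-oxo-2-(2-phenylethyl)-5,6,7,8-tetrahydro-4H-chromene-5,6,7,8-tetrayl tetraacetate | O=c1cc(CCc2ccccc2)oc2c1[C@H](OC(C)=O)[C@@H](OC(C)=O)[C@@H](OC(C)=O)[C@@H]2OC(C)=O
F9 | step 9 | (5S,6R,7R,8S)-4-oxo-5-{[4-oxo-2-(2-phenylethyl)-7-(prop-2-en-1-yloxy)-4H-chromen-6-yl]oxy}-2-(2-phenylethyl)-5,6,7,8-tetrahydro-4H-chromene-6,7,8-triyl triacetate | O=c1cc(CCc2ccccc2)oc2c1[C@H](Oc1cc3c(=O)cc(CCc4ccccc4)oc3cc1OCC=C)[C@@H](OC(C)=O)[C@@H](OC(C)=O)[C@@H]2OC(C)=O
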